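The numbers in the tables were computed with constants of no real substance.

**At the bench.** You read this flask at 6.0 min. Until then D and L are turning into X and E with Z over the catalyst J, and D is going faster.

all flasks: D 0.50 M; L 0.50 M

| run | Z | J | remark | time |
|---|---|---|---|---|
| larch | 1 M | 2.5 mM | run made earlier |  |
| alder | 1 M | 5.7 mM | run made earlier |  |
| flask | 1.00 M | 3.8 mM |  | 6.0 min |

| run | time / min | D / % | L / % | X / % |
|---|---|---|---|---|
| larch | 0.500 | 47.3 | 47.6 | 2.8 |
| larch | 1.00 | 44.1 | 46.9 | 6.3 |
| larch | 2.00 | 39.2 | 43.9 | 10.8 |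
| larch | 4.00 | 31.4 | 39.6 | 16.8 |
| larch | 8.00 | 24.9 | 35.3 | 24.1 |
| alder | 0.500 | 43.3 | 46.7 | 7.7 |
| alder | 1.00 | 37.8 | 43.3 | 12.4 |
| alder | 2.00 | 29.6 | 37.8 | 19.3 |
| alder | 4.00 | 21.8 | 31.8 | 27.3 |
| alder | 8.00 | 13.5 | 26.1 | 34.1 |

(each reading ± 0.5 percentage points)

- J is single-handed; D and L are mirror images of each other, charged as a racemate, each of them at the stated concentration
- steps that have been proposed: Z -> G; Z + J + D -> J + X; Z + J + L -> J + E; X <-> E; Z + J -> Q
- an excess is the difference of the two amounts in percent of their sum
- an excess is below zero if the other one leads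

- part of the D and L charged together that has reacted at 6.0 min
- excess of X over E in the product at 6.0 min
- excess of L over D among what is left of the two at 6.0 min

**One ratio.** I divide ln of the share of D left by ln of the share of L left at the last reading. Larch gives 2.00 and alder 2.01, so I carry their mean, 2.01, as a reading: the selectivity factor, that same ratio of logarithms. In use, the share of L left is the share of D left raised to one over this factor.

**Leave alone.** Leave J at 3.8 mM, the charge these questions are asked for. Alder, with 5.7 mM against 2.5 mM in larch, had D down to 13.5% against 24.9% at 8.00 min, yet the ratio stayed the same.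

**The forecast.** It gives 45.4% reacted (43.5% to 47.5%), 19% for the product (15.5% to 23%) and 20.5% for the remainder (18% to 23%), on the ground that “D reacts about twice as fast as L”.

**The flask.** It gives 44.8%, 17.9% and 20.0%, each inside its range, so L leads what is left and X leads the product. Z is used by the D step 2.0 times as fast as by the L step at the start, but 1.3 times as fast at 6.00 min, with 44% of D and 66% of L left.

    Z → G (k = 5.40 × 10⁻⁴ s⁻¹)
    Z + J + D → J + X (k = 0.970 M⁻² s⁻¹)
    Z + J + L → J + E (k = 0.490 M⁻² s⁻¹)
    X ⇌ E (k = 6.50 × 10⁻⁴ s⁻¹)
    Z + J → Q (k = 4.00 × 10⁻⁴ M⁻¹ s⁻¹)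

The carried factor turns that D into 66.5% of L. In the neighbour charged with 1.7 M of Z, 24% of D left gives 49.2% of L, and that flask holds 49%.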